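**Retrosynthetic overview**
1. The route rests on the aldol triad across the ring fusion: the tertiary carbinol C4(OH)(iPr) of ring A, the ring-fusion methine C5–H, and the oxygen-bearing C6 of ring B. With C6 as a ketone, C4–C5 is an aldol bond. It is cut to a C5=C6 silyl enol ether on the cycloheptene and an isopropyl ketone at the end of the C1–C2–C3 chain.
2. The enol ether and the quaternary C1 are made together by Me2CuLi/Me3SiCl addition to a 3-substituted 6-methylcyclohepta-2,5-dienone, so no enolate toward the allylic C7 is ever formed.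
3. C2–C3 is cut by a reagent-controlled boron aldol of 3-methylbutan-2-one with the ring B enal. This step is the source of absolute configuration.
4. Ring B is cut at C8=C9 (ring-closing metathesis) and at C1=C5 (Wittig), back to ethyl glyoxylate, isobutene and a butenylphosphonium salt. The ene-derived C6 carbinol is a temporary stereochemical marker.
5. Ring B is formed first, then ring A. The endgame is hydroxyl-directed C6 reduction, anisoylation, desilylation and angeloylation.

Key step: step 12

Remark: daucane numbering is used for all compounds (C1 quaternary, C2 O-bearing, C4 carbinol, C5 ring-fusion CH, C6 O-bearing, C8=C9), β is the face of the C1 methyl group, and the configuration of the temporary C6 centre in 3–17 has no bearing on the target.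

**Step 1**
Reactants: 1 ethyl glyoxylate; 2 2-methylpropene (isobutene)
Product: 3 ethyl (2R)-2-hydroxy-4-methylpent-4-enoate (carbinol carbon = future C6)
Conditions: (R)-BINOL/TiCl2(OiPr)2 (10 mol %), 4 Å MS, CH2Cl2, −30 °C
Reagents that add atoms: none
Why: Asymmetric glyoxylate-ene reaction in which the chiral BINOL–titanium Lewis acid shields one face of the aldehyde while isobutene transfers an allylic hydrogen, which should give the (R)-carbinol that serves only as a temporary marker and is erased in step 10.

**Step 2**
Reactants: 3 ethyl (2R)-2-hydroxy-4-methylpent-4-enoate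
Product: 4 ethyl (2R)-4-methyl-2-(triethylsilyloxy)pent-4-enoate
Conditions: Et3SiCl, imidazole, CH2Cl2, 0 °C
Reagents that add atoms: chlorotriethylsilane, CC[Si](Cl)(CC)CC
Why: Imidazole-promoted silylation of a secondary alcohol, the triethylsilyl group being chosen because it can later be removed beside a tert-butyldimethylsilyl ether.

**Step 3**
Reactants: 4 ethyl (2R)-4-methyl-2-(triethylsilyloxy)pent-4-enoate
Product: 5 (2R)-4-methyl-2-(triethylsilyloxy)pent-4-enal
Conditions: iBu2AlH, CH2Cl2, −78 °C; aq. potassium sodium tartrate
Reagents that add atoms: none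
Why: Partial ester reduction in which the aluminium hemiacetal, stabilised by the α-silyloxy group, persists at −78 °C and collapses to the aldehyde only on work-up, so over-reduction and epimerisation should be avoided.

**Step 4**
Reactants: 6 but-3-en-1-yl(triphenyl)phosphonium bromide; 7 ethyl formate
Product: 9 2-(triphenylphosphoranylidene)pent-4-enal, via but-3-enylidenetriphenylphosphorane 8 (not isolated)
Conditions: KOtBu, THF, 0 °C; then 7, 0 °C to rt
Reagents that add atoms: none
Why: C-formylation of a non-stabilised phosphorus ylide by a formate ester followed by loss of the now acidic α-proton, which should give the stabilised α-allyl formyl ylide.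

**Step 5**
Reactants: 5 (2R)-4-methyl-2-(triethylsilyloxy)pent-4-enal; 9 2-(triphenylphosphoranylidene)pent-4-enal
Product: 10 (2E,4R)-2-allyl-6-methyl-4-(triethylsilyloxy)hepta-2,6-dienal
Conditions: toluene, 90 °C
Reagents that add atoms: none
Why: Wittig olefination with a stabilised α-substituted ylide should give the (E)-enal, i.e. C6 cis to the allyl carbon C10 across C1=C5, which is the geometry ring B needs.

**Step 6**
Reactants: 10 (2E,4R)-2-allyl-6-methyl-4-(triethylsilyloxy)hepta-2,6-dienal
Product: 11 (3R)-5-methyl-3-(triethylsilyloxy)cyclohepta-1,5-diene-1-carbaldehyde (ring B)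
Conditions: second-generation Grubbs catalyst (H2IMes)(PCy3)Cl2Ru=CHPh (5 mol %), CH2Cl2 (high dilution), reflux
Reagents that add atoms: none
Why: Ring-closing metathesis in which the catalyst loads on the monosubstituted allyl terminus and closes onto the methallyl alkene, the cis C1=C5 bond holding both arms together, so the seven-membered ring should form with the trisubstituted C8=C9 bond while the electron-poor enal alkene stays inert.

**Step 7**
Reactants: 11 (3R)-5-methyl-3-(triethylsilyloxy)cyclohepta-1,5-diene-1-carbaldehyde; 12 3-methylbutan-2-one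
Product: 15 (1R)-1-hydroxy-4-methyl-1-[(3R)-5-methyl-3-(triethylsilyloxy)cyclohepta-1,5-dien-1-yl]pentan-3-one, via enol diisopinocampheylborinate 13 (not isolated), via boron aldolate 14 (not isolated)
Conditions: 12, (−)-Ipc2BCl, Et3N, Et2O, 0 °C; then 11, −78 to −20 °C; H2O2, MeOH, pH 7 buffer, 0 °C; chromatography
Reagents that add atoms: none
Why: Boron-mediated aldol addition under reagent control, in which Ipc2BCl/Et3N enolises the ketone on the methyl side only and 13 adds to the aldehyde through a cyclic transition state whose isopinocampheyl groups expose one aldehyde face to give the (R)-carbinol C2, and because C6 already has a single configuration the minor C2 epimer is a diastereomer that chromatography removes.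

**Step 8**
Reactants: 15 (1R)-1-hydroxy-4-methyl-1-[(3R)-5-methyl-3-(triethylsilyloxy)cyclohepta-1,5-dien-1-yl]pentan-3-one
Product: 16 (1R)-1-(tert-butyldimethylsilyloxy)-4-methyl-1-[(3R)-5-methyl-3-(triethylsilyloxy)cyclohepta-1,5-dien-1-yl]pentan-3-one
Conditions: TBSOTf, 2,6-lutidine, CH2Cl2, −78 °C
Reagents that add atoms: tert-butyldimethylsilyl trifluoromethanesulfonate, CC(C)(C)[Si](C)(C)OS(=O)(=O)C(F)(F)F
Why: Silylation with the silyl triflate and a hindered non-nucleophilic base is fast at −78 °C, so retro-aldol cleavage, β-elimination and enol silylation of the ketone should not compete.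

**Step 9**
Reactants: 16 (1R)-1-(tert-butyldimethylsilyloxy)-4-methyl-1-[(3R)-5-methyl-3-(triethylsilyloxy)cyclohepta-1,5-dien-1-yl]pentan-3-one
Product: 17 (1R)-1-(tert-butyldimethylsilyloxy)-1-[(3R)-3-hydroxy-5-methylcyclohepta-1,5-dien-1-yl]-4-methylpentan-3-one
Conditions: PPTS (cat.), MeOH/CH2Cl2, 0 °C
Reagents that add atoms: none
Why: Acid-catalysed methanolysis distinguishes the two silyl ethers on steric grounds, the triethylsilyl ether being cleaved much faster than the hindered tert-butyldimethylsilyl ether.

**Step 10**
Reactants: 17 (1R)-1-(tert-butyldimethylsilyloxy)-1-[(3R)-3-hydroxy-5-methylcyclohepta-1,5-dien-1-yl]-4-methylpentan-3-one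
Product: 18 3-[(1R)-1-(tert-butyldimethylsilyloxy)-4-methyl-3-oxopentyl]-6-methylcyclohepta-2,5-dien-1-one
Conditions: Dess–Martin periodinane, NaHCO3, CH2Cl2, 0 °C; used promptly
Reagents that add atoms: none
Why: Dess–Martin oxidation of the allylic alcohol runs under buffered, essentially neutral conditions, which erases the temporary C6 centre and should give the 2,5-dienone without moving the skipped C8=C9 bond into conjugation.

**Step 11**
Reactants: 18 3-[(1R)-1-(tert-butyldimethylsilyloxy)-4-methyl-3-oxopentyl]-6-methylcyclohepta-2,5-dien-1-one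
Product: 19 (1R)-1-(tert-butyldimethylsilyloxy)-1-[(1R)-1,5-dimethyl-3-(trimethylsilyloxy)cyclohepta-2,5-dien-1-yl]-4-methylpentan-3-one (C5=C6 trimethylsilyl enol ether)
Conditions: Me2CuLi (from MeLi and CuI), Me3SiCl, THF, −78 to −40 °C; Et3N, pentane, cold aq. NaHCO3; used crude
Reagents that add atoms: lithium dimethylcuprate, [Li+].C[Cu-]C; chlorotrimethylsilane, C[Si](C)(C)Cl
Why: Me3SiCl-accelerated conjugate addition of a Gilman cuprate puts methyl on C1 and silylates the enolate oxygen as it forms, which fixes the enol ether at C5=C6 while the hindered saturated isopropyl ketone is left alone at low temperature; the quaternary centre is set by 1,2-induction from C2 (Felkin–Anh-type arrangement with the C2–O bond anti to the incoming copper, C2–H over the π bond and C3 turned away), so methyl and silyloxy group should end up anti along C5–C1–C2–C3, i.e. cis on the future ring A.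

**Step 12**
Reactants: 19 (1R)-1-(tert-butyldimethylsilyloxy)-1-[(1R)-1,5-dimethyl-3-(trimethylsilyloxy)cyclohepta-2,5-dien-1-yl]-4-methylpentan-3-one
Product: 21 2β-(tert-butyldimethylsilyloxy)-4β-hydroxydauc-8-en-6-one (5α-H, trans-fused), via trichlorotitanium aldolate 20 (not isolated)
Conditions: TiCl4 (1.1 equiv), CH2Cl2, −78 °C, then −40 °C; recool to −78 °C, aq. NaHCO3
Reagents that add atoms: none
Why: TiCl4 binds the isopropyl ketone, C5 of the silyl enol ether adds to C4 and Me3SiCl is lost, leaving the titanium aldolate 20; this is an intramolecular Mukaiyama aldol addition to a ketone. Ring A closes in a 5-(enolexo)-exo-trig mode, and only C5 can react because the enol ether was fixed at C5=C6 in step 11, no proton transfer occurs at these temperatures and C7 could only give a bridged ring, so C8=C9 stays out of conjugation. C4 is controlled by the β substituents already on the forming ring (C1 methyl and C2 silyloxy group), which push the isopropyl group to the α face and the oxygen to the β face. C5 is controlled by titanium, since only the aldolate with C6 cis to the C4 oxygen on ring A, that is 5α-H and a trans ring fusion, can close the six-membered O4–Ti–O6 chelate. The closure with the easier orbital overlap (C4 arriving on the face of C5 that carries C2, cis fusion) gives an aldolate that cannot chelate, and on warming to −40 °C it should reopen by retro-aldol cleavage, which regenerates only the C5 nucleophile, and drain into the chelate. The step needs regioselectivity, chemoselectivity and control of two centres, secured in turn by the preformed enol ether, by the cold quench (no dehydration, silyl ether kept) and by the chelate together with the β-face substituents.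

**Step 13**
Reactants: 21 2β-(tert-butyldimethylsilyloxy)-4β-hydroxydauc-8-en-6-one
Product: 22 2β-(tert-butyldimethylsilyloxy)dauc-8-ene-4β,6α-diol
Conditions: Me4NBH(OAc)3, MeCN/AcOH, −30 to 0 °C
Reagents that add atoms: none
Why: Hydroxyl-directed (Evans–Saksena) reduction in which the 4β-hydroxyl replaces an acetate on boron and hydride is delivered through a chair-like six-membered transition state to the β face of C6, which should give the equatorial 6α-alcohol (1,3-anti diol), the reagent itself being too weak to reduce the ketone from the more open α face.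

**Step 14**
Reactants: 22 2β-(tert-butyldimethylsilyloxy)dauc-8-ene-4β,6α-diol; 23 4-methoxybenzoyl chloride
Product: 24 2β-(tert-butyldimethylsilyloxy)-6α-(4-methoxybenzoyloxy)dauc-8-en-4β-ol
Conditions: 23, Et3N, DMAP (cat.), CH2Cl2, 0 °C to rt
Reagents that add atoms: none
Why: DMAP-catalysed acylation is selective for the secondary 6α-hydroxyl because the tertiary C4 hydroxyl next to the isopropyl group is inert under these conditions and C2 is still silylated.

**Step 15**
Reactants: 24 2β-(tert-butyldimethylsilyloxy)-6α-(4-methoxybenzoyloxy)dauc-8-en-4β-ol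
Product: 25 6α-(4-methoxybenzoyloxy)dauc-8-ene-2β,4β-diol
Conditions: HF·pyridine, pyridine, THF, 0 °C to rt
Reagents that add atoms: none
Why: Fluoride-driven Si–O cleavage under buffered, weakly acidic conditions should free the C2 hydroxyl without acyl migration, ester cleavage or ionisation of the tertiary alcohol.

**Step 16**
Reactants: 25 6α-(4-methoxybenzoyloxy)dauc-8-ene-2β,4β-diol; 26 angelic acid ((Z)-2-methylbut-2-enoic acid)
Product: 28 2β-angeloyloxy-6α-(4-methoxybenzoyloxy)dauc-8-en-4β-ol (1R,2R,4R,5S,6S; CNP0204191.1), via angelic 2,4,6-trichlorobenzoic anhydride 27 (not isolated)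
Conditions: 26, 2,4,6-trichlorobenzoyl chloride, Et3N, toluene, rt; then 25, 80 °C (no DMAP)
Reagents that add atoms: none
Why: Yamaguchi-type esterification in which the hindered trichlorobenzoyl carbonyl of 27 directs the C2 hydroxyl to the angeloyl carbonyl, the absence of a nucleophilic catalyst avoids addition–elimination isomerisation of the (Z)-ester to the tiglate, and the tertiary C4 hydroxyl does not react.

**Compound list**
1 | ethyl glyoxylate | O=CC(=O)OCC | starting material
2 | 2-methylpropene | C=C(C)C | starting material
3 | ethyl (2R)-2-hydroxy-4-methylpent-4-enoate | CCOC(=O)[C@H](O)CC(C)=C | intermediate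
4 | ethyl (2R)-4-methyl-2-(triethylsilyloxy)pent-4-enoate | CCOC(=O)[C@H](O[Si](CC)(CC)CC)CC(C)=C | intermediate
5 | (2R)-4-methyl-2-(triethylsilyloxy)pent-4-enal | O=C[C@H](O[Si](CC)(CC)CC)CC(C)=C | intermediate
6 | but-3-en-1-yl(triphenyl)phosphonium bromide | C=CCC[P+](c1ccccc1)(c1ccccc1)c1ccccc1.[Br-] | starting material
7 | ethyl formate | CCOC=O | starting material
8 | but-3-enylidenetriphenylphosphorane (not isolated) | C=CCC=P(c1ccccc1)(c1ccccc1)c1ccccc1 | intermediate
9 | 2-(triphenylphosphoranylidene)pent-4-enal | C=CCC(C=O)=P(c1ccccc1)(c1ccccc1)c1ccccc1 | intermediate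
10 | (2E,4R)-2-allyl-6-methyl-4-(triethylsilyloxy)hepta-2,6-dienal | O=C/C(CC=C)=C/[C@H](O[Si](CC)(CC)CC)CC(C)=C | intermediate
11 | (3R)-5-methyl-3-(triethylsilyloxy)cyclohepta-1,5-diene-1-carbaldehyde | O=CC1=C[C@H](O[Si](CC)(CC)CC)CC(C)=CC1 | intermediate
12 | 3-methylbutan-2-one | CC(C)C(C)=O | starting material
13 | 3-methylbut-1-en-2-yl diisopinocampheylborinate (not isolated) | C=C(OB([C@@H]1C[C@@H]2C[C@H]([C@H]1C)C2(C)C)[C@@H]1C[C@@H]2C[C@H]([C@H]1C)C2(C)C)C(C)C | intermediate
14 | diisopinocampheylboron aldolate of 15 (not isolated) | CC(C)C(=O)C[C@@H](OB([C@@H]1C[C@@H]2C[C@H]([C@H]1C)C2(C)C)[C@@H]1C[C@@H]2C[C@H]([C@H]1C)C2(C)C)C1=C[C@H](O[Si](CC)(CC)CC)CC(C)=CC1 | intermediate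
15 | (1R)-1-hydroxy-4-methyl-1-[(3R)-5-methyl-3-(triethylsilyloxy)cyclohepta-1,5-dien-1-yl]pentan-3-one | CC(C)C(=O)C[C@@H](O)C1=C[C@H](O[Si](CC)(CC)CC)CC(C)=CC1 | intermediate
16 | (1R)-1-(tert-butyldimethylsilyloxy)-4-methyl-1-[(3R)-5-methyl-3-(triethylsilyloxy)cyclohepta-1,5-dien-1-yl]pentan-3-one | CC(C)C(=O)C[C@@H](O[Si](C)(C)C(C)(C)C)C1=C[C@H](O[Si](CC)(CC)CC)CC(C)=CC1 | intermediate
17 | (1R)-1-(tert-butyldimethylsilyloxy)-1-[(3R)-3-hydroxy-5-methylcyclohepta-1,5-dien-1-yl]-4-methylpentan-3-one | CC(C)C(=O)C[C@@H](O[Si](C)(C)C(C)(C)C)C1=C[C@H](O)CC(C)=CC1 | intermediate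
18 | 3-[(1R)-1-(tert-butyldimethylsilyloxy)-4-methyl-3-oxopentyl]-6-methylcyclohepta-2,5-dien-1-one | CC(C)C(=O)C[C@@H](O[Si](C)(C)C(C)(C)C)C1=CC(=O)CC(C)=CC1 | intermediate
19 | (1R)-1-(tert-butyldimethylsilyloxy)-1-[(1R)-1,5-dimethyl-3-(trimethylsilyloxy)cyclohepta-2,5-dien-1-yl]-4-methylpentan-3-one | CC(C)(C)[Si](C)(C)O[C@H](CC(=O)C(C)C)[C@@]1(C)C=C(O[Si](C)(C)C)CC(C)=CC1 | intermediate
20 | trichlorotitanium aldolate of 21 (O4–Ti–O6 chelate, not isolated) | CC(C)(C)[Si](C)(C)O[C@@H]1C[C@@](O[Ti](Cl)(Cl)Cl)(C(C)C)[C@@H]2C(=O)CC(C)=CC[C@]21C | intermediate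
21 | 2β-(tert-butyldimethylsilyloxy)-4β-hydroxydauc-8-en-6-one | CC(C)(C)[Si](C)(C)O[C@@H]1C[C@@](O)(C(C)C)[C@@H]2C(=O)CC(C)=CC[C@]21C | intermediate
22 | 2β-(tert-butyldimethylsilyloxy)dauc-8-ene-4β,6α-diol | CC(C)(C)[Si](C)(C)O[C@@H]1C[C@@](O)(C(C)C)[C@@H]2[C@@H](O)CC(C)=CC[C@]21C | intermediate
23 | 4-methoxybenzoyl chloride | COc1ccc(cc1)C(=O)Cl | starting material
24 | 2β-(tert-butyldimethylsilyloxy)-6α-(4-methoxybenzoyloxy)dauc-8-en-4β-ol | CC(C)(C)[Si](C)(C)O[C@@H]1C[C@@](O)(C(C)C)[C@@H]2[C@@H](OC(=O)c3ccc(OC)cc3)CC(C)=CC[C@]21C | intermediate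
25 | 6α-(4-methoxybenzoyloxy)dauc-8-ene-2β,4β-diol | O[C@@H]1C[C@@](O)(C(C)C)[C@@H]2[C@@H](OC(=O)c3ccc(OC)cc3)CC(C)=CC[C@]21C | intermediate
26 | angelic acid | C/C=C(/C)C(=O)O | starting material
27 | angelic 2,4,6-trichlorobenzoic anhydride (not isolated) | C/C=C(/C)C(=O)OC(=O)c1c(Cl)cc(Cl)cc1Cl | intermediate
28 | 2β-angeloyloxy-6α-(4-methoxybenzoyloxy)dauc-8-en-4β-ol (CNP0204191.1) | C/C=C(/C)C(=O)O[C@@H]1C[C@@](O)(C(C)C)[C@@H]2[C@@H](OC(=O)c3ccc(OC)cc3)CC(C)=CC[C@]21C | target

**Step count**
Total step count: 16.
Longest linear sequence: 15 (steps 1–3 and 5–16).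

**Steps most likely to fail**

Step 12 (ring A closure).
- What may go wrong: the kinetically easier cis-fused closure may fail to equilibrate, the aldolate may reopen on quench, or the tertiary aldolate may dehydrate on warming.
- Fallback, from 19 back to 21: N-bromosuccinimide (THF, −78 °C) should convert the enol ether regiospecifically into 2-bromo-3,6-dimethyl-3-[(1R)-1-(tert-butyldimethylsilyloxy)-4-methyl-3-oxopentyl]cyclohept-5-en-1-one F1.
- SmI2 (2 equiv, THF, −78 °C) then reduces the C–Br bond to the trivalent samarium enolate at C5. This enolate adds to the C4 ketone through a closed, chelated transition state (intramolecular samarium Reformatsky reaction). The metal links O4 and O6 from the start rather than after equilibration.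

Step 11 (methyl addition).
- What may go wrong: addition to the hindered β,β-disubstituted acceptor may be slow, enolisation at C7 or C10 may compete, and facial selectivity may be poor or reversed because the C3 chain is pressed against C10 in the favoured arrangement.
- Fallback, from 18 back to 19: stereocontrol is moved from the substrate to a chiral catalyst. This is a copper-catalysed asymmetric conjugate addition of Me3Al with copper thiophene-2-carboxylate Cu(O2CC4H3S) and a chiral phosphoramidite ligand (Et2O, −30 °C), the ligand antipode being chosen for the required face.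
- The aluminium enolate is silylated with Me3SiOTf. No compound outside the list is made (F0).

Step 13 (C6 reduction).
- What may go wrong: the hindered tertiary hydroxyl may exchange sluggishly with the borohydride, so that undirected hydride attack from the open α face takes over and gives the wrong C6 epimer.
- Fallback, from 21 back to 22: hydride delivery is replaced by single-electron reduction with SmI2 in THF/MeOH at 0 °C.
- The samarium ketyl is chelated by the C4 oxygen and is protonated to the more stable equatorial alcohol, i.e. the 1,3-anti diol. No compound outside the list is made (F0).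

**Further compounds**
F1 | step 12 | 2-bromo-3,6-dimethyl-3-[(1R)-1-(tert-butyldimethylsilyloxy)-4-methyl-3-oxopentyl]cyclohept-5-en-1-one (C5 bromide, either epimer) | CC(C)(C)[Si](C)(C)O[C@H](CC(=O)C(C)C)[C@@]1(C)C(Br)C(=O)CC(C)=CC1
F0 | step 11 | none | none
F0 | step 13 | none | none
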